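**Small charge.** A small charge of substrate, 0.050 M, meets 0.0500 M of solid reagent, none of it in solution at the start. Thursday's, Wednesday's and Friday's run at 25 °C, 40 °C and 55 °C.

| flask | substrate | solid reagent | temperature | remark | time |
|---|---|---|---|---|---|
| alpha | 0.025 M | 0.050 M | 20 °C | run made earlier |  |
| delta | 0.10 M | 0.050 M | 40 °C | run made earlier |  |
| eta | 0.050 M | 0.075 M | 20 °C | run made earlier |  |
| Thursday's | 0.050 M | 0.0500 M | 25 °C |  | 4.0 min |
| Wednesday's | 0.050 M | 0.0500 M | 40 °C |  | 4.0 min |
| Friday's | 0.050 M | 0.0500 M | 55 °C |  | 4.0 min |

alpha run (percent of the substrate charged): time / min: mono adduct / % = 0.333: 0.8; 0.500: 0.2; 0.833: 1.9; 1.33: 4.5; 2.50: 10.3; 4.00: 21.0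

delta run (percent of the substrate charged): time / s: mono adduct / % = 20.0: 0.7; 40.0: 2.2; 60.0: 5.1; 80.0: 5.7; 120: 8.7

eta run (percent of the substrate charged): time / min: mono adduct / % = 0.333: 0.9; 1.00: 2.5; 2.00: 6.7; 3.00: 11.6; 4.00: 17.8

(scatter of a reading: 0.5 percentage points)

- solid reagent is a solid; its amount is given per volume of the solution
- the analysis behind the earlier runs scatters by 0.5 percentage points, standard deviation
- at the start none of the solid reagent is in solution

- which of the two there is more of at the end, Thursday's (bis adduct / mono adduct)
- which of the two there is more of at the end, Wednesday's (bis adduct / mono adduct)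
- which of the two there is more of at the end, Friday's (bis adduct / mono adduct)
- mono adduct at the end, in percent of the substrate charged, Thursday's
- mono adduct at the end, in percent of the substrate charged, Wednesday's
- mono adduct at the end, in percent of the substrate charged, Friday's

**Two rates.** We count turnovers: the late rise of c(mono adduct), times the time, over the charge of substrate. Eta has our substrate charge at 20 °C, and from 2.00 min to 4.00 min it climbs at 0.00278 M min⁻¹. Delta has twice that substrate and runs warmer, and from 40.0 s to 120 s it climbs at 0.00487 M min⁻¹. This reading is our feed ceiling, the rate at which c(mono adduct) rises in delta.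

**Their ratio.** A step first order in substrate doubles on that charge by itself, and warmth adds to it. Yet the ratio reads 1.75, below 2. Delta also holds less solid reagent, 0.050 M against 0.075 M. So we read dissolving as the rate-limiting step of the warm flasks.

**Our count.** Over 4.0 min on 0.050 M, the two rates count to 22.2% and 39.0% of the charge. The lag is ignored, so both counts run high. We expect Thursday's, just warmer than eta, near the lower count. We expect Wednesday's and Friday's close together, under the upper one. The earlier runs list no bis adduct, so we assume, without a reading, that mono adduct leads it.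

**The forecast.** The forecast has mono adduct leading on Thursday's, Wednesday's and Friday's, with 16%, 32% and 52%, the last above our upper count, “with Friday's limited by depletion”.

**The flasks.** Thursday's ends with 21.2% mono adduct and 1.96% bis adduct, Wednesday's with 29.3% and 4.99%, and Friday's with 32.0% and 7.57%.

    substrate + partner → mono adduct (k = 0.169 M⁻¹ s⁻¹, Ea = 57.0 kJ mol⁻¹)
    substrate + partner → other mono adduct (k = 0.0842 M⁻¹ s⁻¹, Ea = 68.0 kJ mol⁻¹)
    partner + mono adduct → bis adduct (k = 0.00215 M⁻¹ s⁻¹, Ea = 60.0 kJ mol⁻¹)
    partner + other mono adduct → bis adduct (k = 0.257 M⁻¹ s⁻¹, Ea = 56.0 kJ mol⁻¹)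
    solid reagent ⇌ partner, rate k5*(cs5 - [partner]) while solid is left; crystals form when [partner] > cs5 (solubility = 21.0 mM, k = 0.00717 s⁻¹)
    (constants at 25 °C)

**The ceiling.** Friday's 32.0% stands under the count of 39.0%. On Friday's, solid reagent leaves the solid at 0.00842 M min⁻¹ on average, against a full dissolving rate of 0.00903 M min⁻¹, while mono adduct gains 0.00400 M min⁻¹ on average. A neighbour like Thursday's, with 0.20 M substrate, counts by 0.00487 M min⁻¹ to 9.74% and gives 9.43%.

(All runs are simulated from invented constants.)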